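**Retrosynthetic overview**

1. Numbering: ring A is the six-membered ring C3a–C4–C5–C6–C7–C7a, ring B the dihydrofuran O1–C2–C3–C3a–C7a, C1' the carbinol carbon, C1'' the prenyl CH2. The strategy rests on the quaternary C3a: of its two CH2 arms, C3 of ring B and C1'' of the prenyl group, the latter lies on the same face of ring B as the C2–C1' bond (C2 R, C3a S).
2. Key disconnection: C3a–C3 and C3a–C1'' are both cut back to one nucleophilic carbon, C3a–H of an O-alkylated acyl trione that carries a primary iodide at C3 and a bromoacetate on the C1' oxygen. One base treatment closes ring B and then a seven-membered lactone bridging C3a and the C1' oxygen.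
3. After the key step: thiolysis, Fukuyama reduction and Wittig isopropylidenation turn the C1''–C(=O)–O bridge into the prenyl group and the free tertiary alcohol.
4. Before the key step: ring A is filicinic acid. Its oxygen between the two CH groups opens (2S,3S)-epoxygeranyl silyl ether at C2 (inversion sets C2, retention sets C1'). C-acylation with (R)-2-methylbutanoic acid, iodide and bromoacetate follow.
5. Ring order: ring A (present from the start), then ring B and the bridged lactone (both in the key step), then the lactone is opened.

Key step: step 10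

Remark: each enolised trione is drawn as one tautomer; which enol oxygen carries the proton (or the silyl group in 12, 13 and 15) does not affect the chemistry.

**Route**

Step 1
Reactants: 1 2,4,6-trihydroxyacetophenone
Product: 2 acetylfilicinic acid
Conditions: MeI (2.2 equiv), NaOMe (3 equiv), MeOH, 0 °C to rt
Reagents that add atoms: iodomethane, CI
Why: dearomatising double C-methylation of the acylphloroglucinol polyanion at one ring carbon flanked by two phenoxide oxygens is the established entry to acylfilicinic acids, and over-methylated material should be separable by crystallisation.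

Step 2
Reactants: 2 acetylfilicinic acid
Product: 3 filicinic acid
Conditions: 6 M aq. HCl, reflux
Reagents that add atoms: none
Why: acid-mediated retro-Claisen deacylation of the beta-triketone should leave the symmetric trione, in which one oxygen lies between two CH groups and the other two lie next to the gem-dimethyl carbon.

Step 3
Reactants: 4 geraniol
Product: 5 (2S,3S)-2,3-epoxygeraniol
Conditions: Ti(OiPr)4 (5 mol%), L-(+)-diethyl tartrate (7 mol%), t-BuOOH, 4 Å MS, CH2Cl2, −20 °C
Reagents that add atoms: tert-butyl hydroperoxide, CC(C)(C)OO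
Why: Sharpless asymmetric epoxidation with the L-(+)-tartrate ligand delivers oxygen to the allylic alkene face that gives the (2S,3S) epoxide, which fixes the future C2 and C1', and the remote 6,7-alkene is not touched.

Step 4
Reactants: 5 (2S,3S)-2,3-epoxygeraniol
Product: 6 epoxygeranyl TBS ether
Conditions: TBSCl, imidazole, CH2Cl2, 0 °C to rt
Reagents that add atoms: tert-butyldimethylsilyl chloride, CC(C)(C)[Si](C)(C)Cl
Why: standard silyl ether formation at the primary alcohol blocks the Payne rearrangement that base would otherwise trigger in the next step.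

Step 5
Reactants: 3 filicinic acid; 6 epoxygeranyl TBS ether
Product: 7 filicinic acid sec-alkyl enol ether
Conditions: 3 (3 equiv), Cs2CO3 (0.5 equiv), DMF, 90 °C
Reagents that add atoms: none
Why: base-mediated SN2 opening of a 2,2,3-trisubstituted epoxide by an acidic O–H nucleophile (O-alkylation of a vinylogous acid) at the secondary carbon inverts C2 to R and leaves the S tertiary carbinol untouched; the hindered electrophile should choose oxygen over carbon and the oxygen between the two CH groups over those beside the gem-dimethyl carbon.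

Step 6
Reactants: 7 filicinic acid sec-alkyl enol ether; 8 (R)-2-methylbutanoic acid
Product: 10 acyl trione TBS ether, via enol ester 9 (not isolated)
Conditions: DCC (1.3 equiv), DMAP (1.0 equiv), CH2Cl2, 0 °C to rt
Reagents that add atoms: none
Why: Steglich O-acylation of the enol followed by DMAP-mediated O-to-C acyl migration is the standard route to 2-acyl-1,3-diones; the two nucleophilic ring carbons of 7 are equivalent by symmetry so one C-acyl product is possible, the tertiary alcohol is too hindered to be esterified, and no strong base is present to epimerise the R centre.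

Step 7
Reactants: 10 acyl trione TBS ether
Product: 11 acyl trione diol
Conditions: TBAF (3 equiv), THF, 0 °C to rt; AcOH quench; used at once
Reagents that add atoms: none
Why: fluoride cleavage of the primary silyl ether is carried out on the acyl trione as its delocalised enolate, which shields the enol ether carbon from the liberated primary alcohol.

Step 8
Reactants: 11 acyl trione diol
Product: 13 iodo silyl enol ether, via silyl enol ether alcohol 12 (not isolated)
Conditions: i-Pr3SiCl (1.1 equiv), Et3N (1.5 equiv), CH2Cl2, 0 °C; then PPh3 (1.5 equiv), I2 (1.5 equiv), imidazole (2 equiv), 0 °C to rt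
Reagents that add atoms: triisopropylsilyl chloride, CC(C)[Si](Cl)(C(C)C)C(C)C; iodine, I-I
Why: the acidic enol is silylated chemoselectively (as a carboxylic acid would be, alcohols needing a nucleophilic catalyst), so no enolate is present during the Appel iodination of the primary alcohol and ring B cannot close prematurely; the tertiary alcohol does not react.

Step 9
Reactants: 13 iodo silyl enol ether; 14 bromoacetyl bromide
Product: 16 iodo bromoacetate precursor, via silylated bromoacetate 15 (not isolated)
Conditions: 14 (1.5 equiv), pyridine (3 equiv), CH2Cl2, −20 to 0 °C; then HF·pyridine, THF, 0 °C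
Reagents that add atoms: none
Why: acylation of the tertiary alcohol with the acid bromide and pyridine gives a single ester because the enol is still masked, and acidic fluoride then removes the vinylogous silyl ester without base, so the neutral precursor is obtained with both electrophiles intact.

Step 10
Reactants: 16 iodo bromoacetate precursor
Product: 18 bridged lactone, via ring B enol 17 (not isolated)
Conditions: Cs2CO3 (4 equiv), MeCN, 40 °C, 16 added over 8 h to 2 mM final concentration
Reagents that add atoms: none
Why: Proposed new method: carbonate deprotonates the vinylogous acid of 16 and the C3a terminus of the dienolate displaces the primary iodide (C3a–C3); the new C3a–H of 17, flanked by the C4 carbonyl and the C7a=C7 vinylogous ester, is removed in turn and the enolate displaces bromide from the ester on the C1' oxygen (C3a–C1''); the closest known reactions are the intramolecular C-alkylation of cyclic beta-dicarbonyl enolates by omega-halides and their quaternisation by alpha-halo esters, whereas the tandem use on one carbon through a lactone tether is without direct precedent. Ring B closes in the 5-exo-tet mode with the enolate double bond exocyclic to the new ring, and the lactone closes in the 7-exo-tet mode. The only new stereocentre, C3a, is set by connectivity: the four-atom ester bridge can span C2 and C3a of the five-membered ring only cis, so the configuration of C2 from the epoxide dictates that of C3a, and the C3a–H centre of 17 is enolised again so its configuration does not matter. The step needs C- over O-alkylation and cyclisation over oligomerisation: attack through C3a gives five- and seven-membered rings whereas attack through the C4 oxygen would need seven- and nine-membered rings, C7 is blocked by the acyl group, and slow addition at high dilution suppresses intermolecular attack on the bromoacetate. Because both electrophiles hang from the C2–C1' unit, the reverse order (bromoacetate first through an eight-membered ring, iodide second) would converge on the same lactone.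

Step 11
Reactants: 18 bridged lactone
Product: 19 hydroxy S-ethyl thioester
Conditions: AlMe3 (3 equiv), EtSH (3.3 equiv), CH2Cl2, 0 °C; then 18, 0 °C to rt; aq. potassium sodium tartrate
Reagents that add atoms: ethanethiol, CCS (used as Me2AlSEt, C[Al](C)SCC)
Why: thiolysis of a lactone with dimethylaluminium ethanethiolate should open the strained bridged ester at its acyl carbon to the thioester and release the tertiary C1' alcohol, while the C7a enol ether carbon is shielded by the adjacent quaternary C3a.

Step 12
Reactants: 19 hydroxy S-ethyl thioester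
Product: 20 hydroxy aldehyde
Conditions: Et3SiH (3 equiv), 10% Pd/C (10 mol%), acetone, rt
Reagents that add atoms: none
Why: Fukuyama reduction converts the thioester to the aldehyde and leaves the ketones, the enone and the trisubstituted alkene untouched.

Step 13
Reactants: 20 hydroxy aldehyde
Product: 21 target (CNP0306408.2)
Conditions: i-PrPPh3I (3.5 equiv), n-BuLi (3.3 equiv), THF, 0 °C; then 20, −78 to 0 °C
Reagents that add atoms: isopropyltriphenylphosphonium iodide, CC(C)[P+](c1ccccc1)(c1ccccc1)c1ccccc1.[I-]
Why: Wittig olefination with the non-stabilised isopropylidene ylide should take the unhindered aldehyde far faster than the three flanked ketones; the excess ylide covers the tertiary alkoxide and the low temperature protects the alpha centre of the acyl group.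

**Compound list**

1 | 2,4,6-trihydroxyacetophenone | CC(=O)c1c(O)cc(O)cc1O | starting material
2 | acetylfilicinic acid, 2-acetyl-3,5-dihydroxy-4,4-dimethylcyclohexa-2,5-dien-1-one | CC(=O)C1=C(O)C(C)(C)C(O)=CC1=O | intermediate
3 | filicinic acid, 3,5-dihydroxy-4,4-dimethylcyclohexa-2,5-dien-1-one | CC1(C)C(O)=CC(=O)C=C1O | intermediate
4 | geraniol, (2E)-3,7-dimethylocta-2,6-dien-1-ol | CC(C)=CCC/C(C)=C/CO | starting material
5 | (2S,3S)-2,3-epoxygeraniol, [(2S,3S)-3-methyl-3-(4-methylpent-3-en-1-yl)oxiran-2-yl]methanol | OC[C@@H]1O[C@@]1(C)CCC=C(C)C | intermediate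
6 | tert-butyldimethylsilyl ether of 5 | CC(C)(C)[Si](C)(C)OC[C@@H]1O[C@@]1(C)CCC=C(C)C | intermediate
7 | 3-{[(2R,3S)-1-(tert-butyldimethylsilyloxy)-3-hydroxy-3,7-dimethyloct-6-en-2-yl]oxy}-5-hydroxy-6,6-dimethylcyclohexa-2,4-dien-1-one | CC1(C)C(O)=CC(O[C@@H]([C@@](C)(O)CCC=C(C)C)CO[Si](C)(C)C(C)(C)C)=CC1=O | intermediate
8 | (R)-2-methylbutanoic acid | CC[C@@H](C)C(=O)O | starting material
9 | enol (R)-2-methylbutanoate of 7 (ester at the remaining enol oxygen) | CC[C@@H](C)C(=O)OC1=CC(O[C@@H]([C@@](C)(O)CCC=C(C)C)CO[Si](C)(C)C(C)(C)C)=CC(=O)C1(C)C | intermediate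
10 | 3-{[(2R,3S)-1-(tert-butyldimethylsilyloxy)-3-hydroxy-3,7-dimethyloct-6-en-2-yl]oxy}-5-hydroxy-6,6-dimethyl-2-[(2R)-2-methylbutanoyl]cyclohexa-2,4-dien-1-one | CC[C@@H](C)C(=O)C1=C(O[C@@H]([C@@](C)(O)CCC=C(C)C)CO[Si](C)(C)C(C)(C)C)C=C(O)C(C)(C)C1=O | intermediate
11 | 3-{[(2R,3S)-1,3-dihydroxy-3,7-dimethyloct-6-en-2-yl]oxy}-5-hydroxy-6,6-dimethyl-2-[(2R)-2-methylbutanoyl]cyclohexa-2,4-dien-1-one | CC[C@@H](C)C(=O)C1=C(O[C@@H]([C@@](C)(O)CCC=C(C)C)CO)C=C(O)C(C)(C)C1=O | intermediate
12 | 5-O-triisopropylsilyl enol ether of 11 | CC[C@@H](C)C(=O)C1=C(O[C@@H]([C@@](C)(O)CCC=C(C)C)CO)C=C(O[Si](C(C)C)(C(C)C)C(C)C)C(C)(C)C1=O | intermediate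
13 | 3-{[(2S,3S)-3-hydroxy-1-iodo-3,7-dimethyloct-6-en-2-yl]oxy}-6,6-dimethyl-2-[(2R)-2-methylbutanoyl]-5-(triisopropylsilyloxy)cyclohexa-2,4-dien-1-one | CC[C@@H](C)C(=O)C1=C(O[C@@H]([C@@](C)(O)CCC=C(C)C)CI)C=C(O[Si](C(C)C)(C(C)C)C(C)C)C(C)(C)C1=O | intermediate
14 | bromoacetyl bromide | BrCC(=O)Br | starting material
15 | bromoacetate of 13 at the tertiary oxygen | CC[C@@H](C)C(=O)C1=C(O[C@@H]([C@@](C)(OC(=O)CBr)CCC=C(C)C)CI)C=C(O[Si](C(C)C)(C(C)C)C(C)C)C(C)(C)C1=O | intermediate
16 | key-step precursor, (2S,3S)-2-({5-hydroxy-4,4-dimethyl-2-[(2R)-2-methylbutanoyl]-3-oxocyclohexa-1,5-dien-1-yl}oxy)-1-iodo-3,7-dimethyloct-6-en-3-yl bromoacetate | CC[C@@H](C)C(=O)C1=C(O[C@@H]([C@@](C)(OC(=O)CBr)CCC=C(C)C)CI)C=C(O)C(C)(C)C1=O | intermediate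
17 | ring B closed enol, (2R)-2-[(2S)-2-(bromoacetoxy)-6-methylhept-5-en-2-yl]-4-hydroxy-5,5-dimethyl-7-[(2R)-2-methylbutanoyl]-2,3-dihydro-1-benzofuran-6(5H)-one | CC[C@@H](C)C(=O)C1=C2O[C@@H]([C@@](C)(OC(=O)CBr)CCC=C(C)C)CC2=C(O)C(C)(C)C1=O | intermediate
18 | bridged lactone: (2R,3aR)-5,5-dimethyl-7-[(2R)-2-methylbutanoyl]-2,3-dihydro-1-benzofuran-4,6(3aH,5H)-dione whose C2 and C3a are bridged by –C(CH3)(CH2CH2CH=C(CH3)2)–O–C(=O)–CH2– (C1' S) | CC[C@@H](C)C(=O)C1=C2O[C@@H]([C@@](C)(O3)CCC=C(C)C)C[C@]2(CC3=O)C(=O)C(C)(C)C1=O | intermediate
19 | S-ethyl {(2R,3aR)-2-[(2S)-2-hydroxy-6-methylhept-5-en-2-yl]-5,5-dimethyl-7-[(2R)-2-methylbutanoyl]-4,6-dioxo-2,3,5,6-tetrahydro-1-benzofuran-3a(4H)-yl}ethanethioate | CC[C@@H](C)C(=O)C1=C2O[C@@H]([C@@](C)(O)CCC=C(C)C)C[C@]2(CC(=O)SCC)C(=O)C(C)(C)C1=O | intermediate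
20 | {(2R,3aR)-2-[(2S)-2-hydroxy-6-methylhept-5-en-2-yl]-5,5-dimethyl-7-[(2R)-2-methylbutanoyl]-4,6-dioxo-2,3,5,6-tetrahydro-1-benzofuran-3a(4H)-yl}acetaldehyde | CC[C@@H](C)C(=O)C1=C2O[C@@H]([C@@](C)(O)CCC=C(C)C)C[C@]2(CC=O)C(=O)C(C)(C)C1=O | intermediate
21 | (2R,3aS)-2-[(2S)-2-hydroxy-6-methylhept-5-en-2-yl]-5,5-dimethyl-7-[(2R)-2-methylbutanoyl]-3a-(3-methylbut-2-en-1-yl)-2,3-dihydro-1-benzofuran-4,6(3aH,5H)-dione | CC[C@@H](C)C(=O)C1=C2O[C@@H]([C@@](C)(O)CCC=C(C)C)C[C@]2(CC=C(C)C)C(=O)C(C)(C)C1=O | target

**Step count**

Total steps: 13. Longest linear sequence: 11 steps (geraniol 4 to target 21, steps 3 to 13); filicinic acid 3 is made in two steps and joins at step 5.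

**Steps most likely to fail**

Step 10 (proposed new method). Intermolecular alkylation by the bromoacetate or O-alkylation may outrun the slow closure of ring B at the beta-branched iodide, and the second closure may stall on the strain of the bridged ring. The fallback runs the two alkylations as separate, individually known operations; it sets out from 13 and comes back at 18. Treating 13 with CsF in MeCN removes the silyl group, and the enolate closes ring B with no bromoacetate present, giving the ring B hydroxy enol F1. Bromoacetyl bromide and pyridine (2.5 equiv) then acylate both the enol and the tertiary hydroxyl to the bis(bromoacetate) F2. Cold aqueous NaHCO3 hydrolyses the enol ester to 17, which is now isolated. Cs2CO3 in dilute MeCN then has only the lactone closure to perform and gives 18.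

Step 5. The opening may be too slow at the hindered, inductively deactivated C2, or it may proceed through the ring carbon or at the tertiary epoxide carbon. The fallback never breaks the C2–O bond; it sets out from 4 and comes back at 7. Geraniol 4 is epoxidised with D-(−)-diethyl tartrate to (2R,3R)-2,3-epoxygeraniol F3. Dilute HClO4 in aqueous THF brings water in at the tertiary carbon with inversion to give the (2R,3S)-triol F4, which is silylated at the primary hydroxyl to the diol silyl ether F5. F5 is condensed through its secondary hydroxyl with filicinic acid 3 under acid catalysis (pyridinium p-toluenesulfonate, benzene, azeotropic removal of water) to the vinylogous ester 7, with retention at C2.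

Step 11. The thiolate may add to the C7a vinylogous ester carbon and open ring B, or the hindered lactone may open incompletely. The fallback separates ring opening from thioester formation; it sets out from 18 and comes back at 19. Me3SnOH in 1,2-dichloroethane at 70 °C hydrolyses the lactone to the hydroxy acid F6, and a Steglich thioesterification (EtSH, DCC, catalytic DMAP) gives 19.

**Further compounds**

F1 | step 10 | ring B hydroxy enol, (2R)-4-hydroxy-2-[(2S)-2-hydroxy-6-methylhept-5-en-2-yl]-5,5-dimethyl-7-[(2R)-2-methylbutanoyl]-2,3-dihydro-1-benzofuran-6(5H)-one | CC[C@@H](C)C(=O)C1=C2O[C@@H]([C@@](C)(O)CCC=C(C)C)CC2=C(O)C(C)(C)C1=O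
F2 | step 10 | bis(bromoacetate) of F1 (enol ester and tertiary ester) | CC[C@@H](C)C(=O)C1=C2O[C@@H]([C@@](C)(OC(=O)CBr)CCC=C(C)C)CC2=C(OC(=O)CBr)C(C)(C)C1=O
F3 | step 5 | (2R,3R)-2,3-epoxygeraniol | OC[C@H]1O[C@]1(C)CCC=C(C)C
F4 | step 5 | (2R,3S)-3,7-dimethyloct-6-ene-1,2,3-triol | OC[C@@H](O)[C@@](C)(O)CCC=C(C)C
F5 | step 5 | (2R,3S)-1-(tert-butyldimethylsilyloxy)-3,7-dimethyloct-6-ene-2,3-diol | CC(C)(C)[Si](C)(C)OC[C@@H](O)[C@@](C)(O)CCC=C(C)C
F6 | step 11 | {(2R,3aR)-2-[(2S)-2-hydroxy-6-methylhept-5-en-2-yl]-5,5-dimethyl-7-[(2R)-2-methylbutanoyl]-4,6-dioxo-2,3,5,6-tetrahydro-1-benzofuran-3a(4H)-yl}acetic acid | CC[C@@H](C)C(=O)C1=C2O[C@@H]([C@@](C)(O)CCC=C(C)C)C[C@]2(CC(=O)O)C(=O)C(C)(C)C1=O
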